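## Structural features

Prebarbigerone is an isoflavone. It is a chromen-4-one, in which the benzo ring A is fused to the 4-pyranone ring C through C4a–C8a, and it carries a 2,4,5-trimethoxyphenyl ring B on C3, a methoxy group on C7 and a 3-methylbut-2-enyl (prenyl) group on C8. There is no stereocentre, so the problem is one of constitution only. Ring A is substituted on four adjacent carbons: C4a (acyl carbon C4), C8a (ring oxygen O1), C8 (prenyl) and C7 (methoxy); C5 and C6 carry hydrogen. The fragile parts are the trisubstituted prenyl olefin, which protic and Lewis acids attack or cyclise onto a neighbouring phenol oxygen, the very electron-rich ring B, and the pyranone, which strong nucleophiles open at C2. The real difficulty is the prenyl group on C8 between two oxygen-bearing carbons, because direct C-prenylation of a 7-hydroxyisoflavone or of a resorcinol ketone competes with attack at C6 and at oxygen. The key step uses the alternation in ring A: oxygen on C7 and C8a, carbon on C8 and C4a, hydrogen on C5. This is the pattern of a chain with a carbonyl on every second carbon whose terminal carbon (the future C5) is at the aldehyde oxidation level. If ring A is closed at C4a–C5 from such a chain, the prenyl group can be put on the one carbon that lies between two carbonyls before any ring exists.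

## Logic of the disconnections

13 to 12. The O–CH3 bond at C7 is cut. The C7 oxygen can then pass through the ring-forming steps as a free hydroxyl, so no protecting group is needed anywhere. The forward methylation has to find a single free hydroxyl, which is the case because the C8a oxygen has by then become O1.

12 to 10. The O1–C2 and C2–C3 bonds are cut and C2 is removed as a one-carbon unit at the formic acid oxidation level. Ring C opens to 10, where ring B is joined to ring A through the C3 methylene and the C4 ketone. The pyranone is traded for a ketone whose methylene is activated twice (carbonyl and aryl) and whose ortho hydroxyl is the internal nucleophile. The forward step must bring in C2 without acid, because 10 has a prenyl group next to a free phenol.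

10 to 9. The C4a–C5 bond of ring A is cut and the ring is unfolded to the eight-carbon chain of 9. Ketones sit on chain C2, C4 and C6 (the future C4, C8a and C7), the prenyl group on C5 (future C8), and C8 (future C5) is an aldehyde masked as a methyl enol ether. Cutting here turns a regiochemical problem on an arene into a question of which chain carbon carries the prenyl group, and it accounts for the missing oxygen at C5 through the oxidation level of the chain end. The forward step must close carbon to carbon (C3 to C8) and not oxygen to carbon, under conditions that leave the prenyl olefin alone. The skeleton of 9 is kept as it stands; what is changed is the way 9 is assembled.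

9 to 8 and 3. The chain bond C2–C3 is cut, between the arylacetyl carbonyl and the methylene. A cut at C4–C5 looks shorter, but it needs an acyl donor that already contains the C2 ketone and the acidic C3 methylene, and such a donor would be deprotonated by the enolate it is meant to acylate. With the cut at C2–C3 the nucleophile is the dianion of 8, which can form at one carbon only, and the electrophile is a simple arylacetyl derivative. The forward step must avoid enolising the benzylic position of the electrophile and must keep the finished triketone away from strong base, which is why 3 is an N-methoxy-N-methylamide.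

3 to 1. The amide C–N bond is cut, which leads back to the commercial acid 1. The forward step is an ordinary amide coupling.

8 to 6 and 7. The bond between the central diketone carbon and the allylic CH2 of the prenyl group is cut. The central carbon of a 1,3-diketone is its natural nucleophilic site, so the prenyl group enters exactly at the future C8. The forward step must alkylate on carbon and not on oxygen, and only once.

6 to 4 and 5. The bond between the acetyl carbonyl carbon and the methylene derived from the methyl group of 4 is cut. This leaves two commercial compounds; 4 supplies the future C8, C7, C6 and C5 with the masked aldehyde already present, and 5 supplies C8a and C4a. The forward step needs the kinetic enolate of 4 and C-acylation.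

## Other disconnections considered

Alternative 1: The cut is the C4–C4a bond of ring C. Forward, the acid (Z)-3-(2-allyl-3-methoxyphenoxy)-2-(2,4,5-trimethoxyphenyl)prop-2-enoic acid A1 would be activated as a mixed trifluoroacetic anhydride, or as its acid chloride with SnCl4. It would acylate the ring A carbon ortho to the ether oxygen and para to the methoxy group to give 8-allyl-7-methoxy-3-(2,4,5-trimethoxyphenyl)chromen-4-one A2. Cross-metathesis of A2 with 2-methylbut-2-ene A3 (second-generation Grubbs catalyst) would then turn allyl into prenyl.
- In its favour: ring A is bought as an arene, and the C3–aryl bond and all four methyl ethers are in place before closure. The site of acylation is enforced, since the other ortho position carries the allyl group and the reacting carbon is activated by the para methoxy group. On the certainty of the ring-closing event this alternative is the equal of the chosen plan or better.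
- Against it here: the closure needs a strong electrophilic activator, so the side chain has to be allyl and a further step with a ruthenium catalyst is spent on repairing it. The electron-rich ring B is a competing nucleophile for an acylium ion of a second molecule. Only the Z acid can close. The placing of a carbon substituent between the two oxygens is not solved but moved into the phenol 2-allyl-3-methoxyphenol A4, whose usual source, a Claisen rearrangement of a meta-substituted allyl aryl ether, can deliver to either ortho position.
- Comparison: on structure, the chosen plan fixes the prenyl position through chain connectivity, whereas this one relies on arene regiochemistry at an earlier stage. On mechanism, it is an electrophilic aromatic substitution under acid against an enolate addition–elimination under mild base that tolerates prenyl as such. On step economy the two are about equal (preparation of A4 and A1, closure and metathesis against seven steps).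

Alternative 2: The cuts are C8–C8a and C6–C7, two bonds of ring A. Forward, 3-ethenyl-5-(2,4,5-trimethoxyphenyl)pyran-4-one A5 would act as a diene through its ring C=C bond (the future C8a=C4a) and the vinyl group. The ynol ether 1-methoxy-5-methylhex-4-en-1-yne A6 would add across it to give racemic 7-methoxy-8-(3-methylbut-2-enyl)-3-(2,4,5-trimethoxyphenyl)-6,8a-dihydrochromen-4-one A7. Removal of the hydrogens on C6 and C8a with a quinone oxidant would then give 13.
- In its favour: two ring bonds form in one operation, and A6 brings the C7 methoxy and C8 prenyl groups in final form and in a fixed 1,2-relationship, so no late O-methylation is needed. On bonds formed per step and on convergence this alternative is better than the chosen plan. The polarisation also matches, since the nucleophilic alkyne carbon that bears the prenyl group meets the electrophilic pyranone carbon next to oxygen.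
- Against it here: the ring C=C bond of a 4-pyranone has vinylogous ester and partly aromatic character, so A5 is a doubtful diene. Ynol ethers are heat-sensitive and prone to stepwise [2+2] addition to enones. A7 must be dehydrogenated in the presence of a prenyl group and ring B, and A7 can also aromatise by β-elimination of the ring oxygen from C8a, which would open ring C. Both A5 and A6 need several steps of their own.
- Comparison: on structure, it carries the 7-OMe/8-prenyl pair in one piece, which is an advantage, but it creates a stereocentre at C8a only to destroy it. On mechanism, it depends on a cycloaddition of uncertain rate and on a selective oxidation, whereas the chosen fold is redox-neutral and driven by aromatisation. On step economy it is probably longer once A5 and A6 are counted.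

Alternative 3: The cut is the C3–C4 bond of ring C. Forward, the aldehyde 4-methoxy-3-(3-methylbut-2-enyl)-2-[2-oxo-2-(2,4,5-trimethoxyphenyl)ethoxy]benzaldehyde A8 would be treated with a triazolium-derived N-heterocyclic carbene and an amidine base. The acyl anion equivalent formed at the aldehyde carbon would add to the tethered aryl ketone to give racemic 3-hydroxy-7-methoxy-8-(3-methylbut-2-enyl)-3-(2,4,5-trimethoxyphenyl)chroman-4-one A9, which would then be dehydrated across C2–C3.
- In its favour: the closure is catalytic, metal-free and nearly neutral, so the prenyl group is safe. Intramolecular aldehyde–ketone benzoin closures to chroman-4-ones are well established, and A8 comes convergently from a salicylaldehyde and a phenacyl halide. In mildness and in precedent for the ring closure itself this alternative is the equal of the chosen plan or better.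
- Against it here: the acceptor is an ortho-methoxy, donor-rich aryl ketone, which is hindered and weakly electrophilic, so aldehyde self-condensation and oxidation of the amino enol can compete. A9 is a tertiary α-hydroxy ketone whose dehydration cannot go by an E1cB path, because the hydroxyl is α and not β to the carbonyl; under ionising conditions aryl migration or attack on the prenyl olefin threatens. As in alternative 1, the prenyl group between two oxygens must first be installed on an aromatic building block.
- Comparison: on structure, it makes and then removes a stereocentre and an extra oxygen at C3, whereas the chosen plan forms no superfluous centre. On mechanism, the ring closure is milder and better precedented, but the dehydration that follows is the weaker link. On step economy it is about equal (aldehyde synthesis, O-alkylation, benzoin, dehydration).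

Key step: step 5

Remark: 6, 8 and 9 are keto–enol mixtures written in the all-keto form; the carbon between two carbonyls (C3 of 8, C5 of 9) is stereogenic only in that form and is labile, so both are racemic; the chain of 9 is numbered C1 (benzylic) to C8 (enol ether carbon), ring positions follow chromen-4-one numbering, and 9 (C23H30O7) and 10 (C22H26O6) differ by exactly one methanol, so the two structures are consistent and need no correction.

Step 1
Reactants: 1 2-(2,4,5-trimethoxyphenyl)acetic acid
Product: 3 N-methoxy-N-methyl-2-(2,4,5-trimethoxyphenyl)acetamide, via acyl imidazole 2 (not isolated)
Conditions: 1,1'-carbonyldiimidazole (1.1 equiv), CH2Cl2, 23 °C; then MeNH(OMe)·HCl (1.2 equiv), 23 °C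
Reagents that add atoms: N,O-dimethylhydroxylamine hydrochloride, CNOC.Cl; 1,1'-carbonyldiimidazole, O=C(n1ccnc1)n1ccnc1 (its imidazole unit stays only in 2)
Why: Activation of the acid as its acyl imidazole followed by aminolysis is a standard amide coupling. The N-methoxy-N-methylamide is chosen because its adduct with a carbanion stays a chelated tetrahedral species until work-up (Weinreb ketone synthesis), which step 4 relies on.

Step 2
Reactants: 4 (E)-4-methoxybut-3-en-2-one; 5 acetyl chloride
Product: 6 (E)-6-methoxyhex-5-ene-2,4-dione (enolised)
Conditions: 4 (2.0 equiv), LiN(SiMe3)2 (2.0 equiv), THF, −78 °C; 5 (1.0 equiv), −78 °C; AcOH, −78 °C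
Reagents that add atoms: none
Why: Crossed Claisen-type C-acylation of the kinetic lithium enolate of 4, which can form only at the methyl group, with an acid chloride; this is the known entry to 1-methoxyalk-1-ene-3,5-diones used for 4-pyranones. The second equivalent of enolate takes up the acidic proton of 6, and the cold acetic acid quench avoids acid-induced closure of 6 to a pyranone.

Step 3
Reactants: 6 (E)-6-methoxyhex-5-ene-2,4-dione; 7 1-bromo-3-methylbut-2-ene (prenyl bromide)
Product: 8 (E)-6-methoxy-3-(3-methylbut-2-enyl)hex-5-ene-2,4-dione (racemic, enolised)
Conditions: K2CO3 (1.5 equiv), acetone, 23 to 40 °C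
Reagents that add atoms: none
Why: C-Alkylation of the potassium enolate of a 1,3-diketone at its central carbon by an allylic bromide (SN2), for which K2CO3 in acetone is the standard carbon-selective medium. The prenyl group is thereby fixed on the carbon that becomes C8, between the two future oxygen-bearing carbons.

Step 4
Reactants: 8 (E)-6-methoxy-3-(3-methylbut-2-enyl)hex-5-ene-2,4-dione; 3 N-methoxy-N-methyl-2-(2,4,5-trimethoxyphenyl)acetamide
Product: 9 (E)-8-methoxy-5-(3-methylbut-2-enyl)-1-(2,4,5-trimethoxyphenyl)oct-7-ene-2,4,6-trione (racemic, mixture of enol tautomers)
Conditions: 8 (1.3 equiv), LiN(i-Pr)2 (2.7 equiv), THF, −78 to −20 °C; 3 (1.0 equiv), −78 to −40 °C; AcOH, THF, −78 °C, then pH 6 phosphate buffer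
Reagents that add atoms: none
Why: Acylation of a 1,3-diketone dianion at its terminal carbon: after the central carbon, only the methyl group of 8 can be deprotonated (the other flank is vinylic), and this more basic carbanion adds to the N-methoxy-N-methylamide (Weinreb ketone synthesis). The tetrahedral adduct hides the C2 ketone until the cold quench, so the C3 methylene of 9 is never acidic in the presence of strong base and 9 cannot fold early.

Step 5
Reactants: 9 (E)-8-methoxy-5-(3-methylbut-2-enyl)-1-(2,4,5-trimethoxyphenyl)oct-7-ene-2,4,6-trione
Product: 10 1-[2,4-dihydroxy-3-(3-methylbut-2-enyl)phenyl]-2-(2,4,5-trimethoxyphenyl)ethanone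
Conditions: Mg(OMe)2 (1.2 equiv), MeOH (0.02 M), N2, 23 to 50 °C; then 1 M HCl to pH 5, 0 °C
Reagents that add atoms: none
Why: Mg(OMe)2 removes the most acidic proton, that of the C3 methylene between the C2 and C4 ketones (C5 is a less acidic, alkyl-substituted methine next to a vinylogous ester carbonyl), and divalent magnesium holds the O(C2)/O(C4) enolate as a six-membered chelate, the same chelate that the product keeps between its ketone and its ortho phenol. The C3 carbon then adds to C8, the β-carbon of the still intact C6 enone, the C6 enolate expels methoxide (addition–elimination, an intramolecular vinylogous aldol-type condensation), and two enolisations of the cyclohexenedione give the resorcinol 10, an aromatisation that makes the sequence irreversible. The closest known reaction type is the base-mediated biomimetic cyclisation of 3,5,7-triketo chains and of their terminal vinylogous esters to resorcinols. Ring A closes in a 6-endo-trig mode, the C7=C8 bond lying inside the new ring, and a 6π electrocyclisation of the C3=C4–C5=C6–C7=C8 trienolate followed by loss of methanol would lead to the same product. No stereocentre is created, and the labile C5 centre of 9 becomes the aromatic carbon C8. The selectivity needed is closure through carbon and not through oxygen: the chelate ties up O(C4), whose attack on C8 would give a 4-pyranone, and methoxide in methanol can reopen such a pyranone to the chain, so that material is funnelled to 10. Other folds are excluded by the substrate, since C5 has no six-membered partner and an aldol of C1 onto C6 would need the least acidic site to attack the least electrophilic carbonyl. The leaving group is the conjugate base of the solvent, so conjugate addition of methoxide to C8 is a degenerate exchange and costs nothing.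

Step 6
Reactants: 10 1-[2,4-dihydroxy-3-(3-methylbut-2-enyl)phenyl]-2-(2,4,5-trimethoxyphenyl)ethanone
Product: 12 7-hydroxy-8-(3-methylbut-2-enyl)-3-(2,4,5-trimethoxyphenyl)chromen-4-one, via enaminone 11 (not isolated)
Conditions: Me2NCH(OMe)2 (3 equiv), toluene, 90 °C
Reagents that add atoms: N,N-dimethylformamide dimethyl acetal, COC(OC)N(C)C
Why: Condensation of the doubly activated methylene with the amide acetal gives enaminone 11; the chelated 2-hydroxyl adds to its aminomethylene carbon and dimethylamine is lost (oxa-Michael addition–elimination), the standard closure of 2-hydroxydeoxybenzoins to isoflavones. The medium is neutral to basic, so the prenyl group next to the free 7-hydroxyl is not cyclised, and any O-methylation of that hydroxyl by the reagent would give 13 itself.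

Step 7
Reactants: 12 7-hydroxy-8-(3-methylbut-2-enyl)-3-(2,4,5-trimethoxyphenyl)chromen-4-one
Product: 13 prebarbigerone, 7-methoxy-8-(3-methylbut-2-enyl)-3-(2,4,5-trimethoxyphenyl)chromen-4-one
Conditions: MeI (1.5 equiv), K2CO3 (2 equiv), acetone, 50 °C
Reagents that add atoms: iodomethane, CI
Why: Williamson ether synthesis (SN2) on the only free hydroxyl, the acidic 7-OH para to the carbonyl. K2CO3 in acetone does not open the pyranone, and no acidic C–H remains for C-methylation.

Compound list

1 | 2-(2,4,5-trimethoxyphenyl)acetic acid | COc1cc(OC)c(CC(=O)O)cc1OC | starting material
2 | 1-(imidazol-1-yl)-2-(2,4,5-trimethoxyphenyl)ethanone (acyl imidazole, not isolated) | COc1cc(OC)c(CC(=O)n2ccnc2)cc1OC | intermediate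
3 | N-methoxy-N-methyl-2-(2,4,5-trimethoxyphenyl)acetamide | COc1cc(OC)c(CC(=O)N(C)OC)cc1OC | intermediate
4 | (E)-4-methoxybut-3-en-2-one | CO/C=C/C(C)=O | starting material
5 | acetyl chloride | CC(=O)Cl | starting material
6 | (E)-6-methoxyhex-5-ene-2,4-dione (enolised) | CO/C=C/C(=O)CC(C)=O | intermediate
7 | 1-bromo-3-methylbut-2-ene (prenyl bromide) | CC(C)=CCBr | starting material
8 | (E)-6-methoxy-3-(3-methylbut-2-enyl)hex-5-ene-2,4-dione (racemic, enolised) | CO/C=C/C(=O)C(CC=C(C)C)C(C)=O | intermediate
9 | (E)-8-methoxy-5-(3-methylbut-2-enyl)-1-(2,4,5-trimethoxyphenyl)oct-7-ene-2,4,6-trione (racemic, enol tautomers) | COc1cc(OC)c(CC(=O)CC(=O)C(CC=C(C)C)C(=O)/C=C/OC)cc1OC | intermediate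
10 | 1-[2,4-dihydroxy-3-(3-methylbut-2-enyl)phenyl]-2-(2,4,5-trimethoxyphenyl)ethanone | COc1cc(OC)c(CC(=O)c2ccc(O)c(CC=C(C)C)c2O)cc1OC | intermediate
11 | (E)-1-[2,4-dihydroxy-3-(3-methylbut-2-enyl)phenyl]-3-(dimethylamino)-2-(2,4,5-trimethoxyphenyl)prop-2-en-1-one (enaminone, not isolated; E drawn, either geometry closes) | CN(C)/C=C(\c1cc(OC)c(OC)cc1OC)C(=O)c1ccc(O)c(CC=C(C)C)c1O | intermediate
12 | 7-hydroxy-8-(3-methylbut-2-enyl)-3-(2,4,5-trimethoxyphenyl)chromen-4-one | COc1cc(OC)c(-c2coc3c(CC=C(C)C)c(O)ccc3c2=O)cc1OC | intermediate
13 | prebarbigerone, 7-methoxy-8-(3-methylbut-2-enyl)-3-(2,4,5-trimethoxyphenyl)chromen-4-one | COc1cc(OC)c(-c2coc3c(CC=C(C)C)c(OC)ccc3c2=O)cc1OC | target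

Total step count: 7. Longest linear sequence: 6 steps (4 to 6 to 8 to 9 to 10 to 12 to 13, steps 2 to 7); step 1 is a one-step side branch that joins at step 4.

Least certain steps

Step 5 (key step). The most likely failures are closure through the enol oxygen on C4 to a 4-pyranone that the mild base does not reopen, and retro-Claisen cleavage of the 2-alkylated 1,3-diketone unit by methoxide, since the C5 carbon is tertiary. Double deprotonation (C3 and C5) would also turn the C6 enone into an enolate and switch off the acceptor. The fallback sets out from 9 and returns at 10. It closes 9 on purpose through oxygen with pyridinium p-toluenesulfonate in CH2Cl2 to 3-(3-methylbut-2-enyl)-2-[2-oxo-3-(2,4,5-trimethoxyphenyl)propyl]pyran-4-one F1. KOH in aqueous MeOH then opens the pyranone by conjugate addition of hydroxide to the enolate of the free formyl triketone, which closes by a 6-exo-trig aldol of C3 on the aldehyde carbon and dehydrates to 10. This is the classical conversion of 4-pyranones into resorcinols, and it replaces the addition–elimination on an enol ether by an aldol condensation on a free aldehyde.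

Step 4. The dianion of 8 may take a benzylic proton from 3 instead of adding to it, and the dianion may fold on itself (terminal carbon onto the enol ether carbon) if it is allowed to warm. The fallback sets out from 3 and 8 and returns at 9. 3 is reduced with i-Bu2AlH (THF, −78 °C) to 2-(2,4,5-trimethoxyphenyl)acetaldehyde F2. F2 is added at −78 °C to the dianion of 8, where carbonyl addition is much faster than proton transfer, to give the aldol (E)-2-hydroxy-8-methoxy-5-(3-methylbut-2-enyl)-1-(2,4,5-trimethoxyphenyl)oct-7-ene-4,6-dione F3 as a mixture of diastereomers. Oxidation of the β-hydroxy ketone with 2-iodoxybenzoic acid (EtOAc, 70 °C) then gives 9.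

Step 3. Alkylation on oxygen, or a second alkylation on carbon, may compete with the wanted mono-C-prenylation, because the enolate of 6 is extended through the methoxyvinyl group and is ambident. The fallback sets out from 4 and returns at 8 by inverting the order of the two C–C bond formations. The kinetic lithium enolate of 4 (LiN(SiMe3)2, THF, 1,3-dimethyl-3,4,5,6-tetrahydropyrimidin-2(1H)-one as cosolvent, −78 °C) is alkylated with 7 to (E)-1-methoxy-7-methylocta-1,6-dien-3-one F4. The lithium enolate of F4 (two equivalents) is then acylated with 5 as in step 2, so the prenyl-bearing carbon becomes the central diketone carbon of 8.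

Step 6. The sequence may stop at enaminone 11, or the amide acetal may be used up in methyl transfer to the phenols before condensation at the hindered methylene is complete. The fallback sets out from 10 and returns at 13, passing by 12. The non-chelated 4-hydroxyl of 10 is methylated selectively (MeI, 1.05 equiv, K2CO3, acetone, 23 °C) to 1-[2-hydroxy-4-methoxy-3-(3-methylbut-2-enyl)phenyl]-2-(2,4,5-trimethoxyphenyl)ethanone F5. Ring C is then closed with triethyl orthoformate, pyridine and catalytic piperidine at 120 °C, the classical orthoformate synthesis of isoflavones, which is basic throughout.

Further compounds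

F1 | step 5 | 3-(3-methylbut-2-enyl)-2-[2-oxo-3-(2,4,5-trimethoxyphenyl)propyl]pyran-4-one | COc1cc(OC)c(CC(=O)Cc2occc(=O)c2CC=C(C)C)cc1OC
F2 | step 4 | 2-(2,4,5-trimethoxyphenyl)acetaldehyde | COc1cc(OC)c(CC=O)cc1OC
F3 | step 4 | (E)-2-hydroxy-8-methoxy-5-(3-methylbut-2-enyl)-1-(2,4,5-trimethoxyphenyl)oct-7-ene-4,6-dione (mixture of diastereomers) | COc1cc(OC)c(CC(O)CC(=O)C(CC=C(C)C)C(=O)/C=C/OC)cc1OC
F4 | step 3 | (E)-1-methoxy-7-methylocta-1,6-dien-3-one | CO/C=C/C(=O)CCC=C(C)C
F5 | step 6 | 1-[2-hydroxy-4-methoxy-3-(3-methylbut-2-enyl)phenyl]-2-(2,4,5-trimethoxyphenyl)ethanone | COc1cc(OC)c(CC(=O)c2ccc(OC)c(CC=C(C)C)c2O)cc1OC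
A1 | alternative 1 | (Z)-3-(2-allyl-3-methoxyphenoxy)-2-(2,4,5-trimethoxyphenyl)prop-2-enoic acid | COc1cc(OC)c(/C(C(=O)O)=C/Oc2cccc(OC)c2CC=C)cc1OC
A2 | alternative 1 | 8-allyl-7-methoxy-3-(2,4,5-trimethoxyphenyl)chromen-4-one | COc1cc(OC)c(-c2coc3c(CC=C)c(OC)ccc3c2=O)cc1OC
A3 | alternative 1 | 2-methylbut-2-ene | CC=C(C)C
A4 | alternative 1 | 2-allyl-3-methoxyphenol | COc1cccc(O)c1CC=C
A5 | alternative 2 | 3-ethenyl-5-(2,4,5-trimethoxyphenyl)pyran-4-one | C=Cc1cocc(-c2cc(OC)c(OC)cc2OC)c1=O
A6 | alternative 2 | 1-methoxy-5-methylhex-4-en-1-yne | COC#CCC=C(C)C
A7 | alternative 2 | 7-methoxy-8-(3-methylbut-2-enyl)-3-(2,4,5-trimethoxyphenyl)-6,8a-dihydrochromen-4-one (racemic) | COC1=C(CC=C(C)C)C2OC=C(c3cc(OC)c(OC)cc3OC)C(=O)C2=CC1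
A8 | alternative 3 | 4-methoxy-3-(3-methylbut-2-enyl)-2-[2-oxo-2-(2,4,5-trimethoxyphenyl)ethoxy]benzaldehyde | COc1cc(OC)c(C(=O)COc2c(C=O)ccc(OC)c2CC=C(C)C)cc1OC
A9 | alternative 3 | 3-hydroxy-7-methoxy-8-(3-methylbut-2-enyl)-3-(2,4,5-trimethoxyphenyl)chroman-4-one (racemic) | COc1cc(OC)c(C2(O)COc3c(CC=C(C)C)c(OC)ccc3C2=O)cc1OC
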